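## Retrosynthetic overview

1. The C5=O / C10–OH pair of 24 is read as a cleaved C5–C10 bond. A Criegee rearrangement of the eudesmane-type trans-decalin hydroperoxide 21 makes the ten-membered ring last, with retention at C10.
2. 21 ⇒ ester 20 ⇒ α-methylene lactone 18 ⇒ lactone 15. The trans-γ-lactone (third ring) comes from enone 13 in one borane step that sets C7, C8 and C9.
3. 13 ⇒ diene 11 by ring-closing metathesis (ring B, second ring). 11 ⇒ ketone 6 plus the allylzinc reagent from chloro ester 8.
4. 6 ⇒ meso ketone 2 plus acrolein. Enantioselective deprotonation and aldol addition set C4 and C10, and this is the only source of absolute configuration in the carbocycle.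
5. 2 ⇒ 2,6-dimethylphenol 1 by arene hydrogenation. This delivers ring A (first ring), both methyl groups and the C5 oxygen.

Assumption: the germacrane numbering of the target (C1–C15) is used on all intermediates, and the (R,R)-lithium amide is taken to leave C4 as R by analogy with its known sense on 4-tert-butylcyclohexanone.

## Route

Step 1
Reactants: 1 2,6-dimethylphenol
Product: 2 cis-2,6-dimethylcyclohexanone (meso)
Conditions: H2 (10 bar), 5% Pd/C, cyclohexane, 120 °C; then cat. NaOMe, MeOH, rt; cis isomer separated by chromatography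
Reagents that add atoms: none
Why: Partial heterogeneous arene hydrogenation of a phenol stops at the ketone on Pd and breaks the aromaticity, and syn H2 delivery followed by base equilibration places both methyl groups equatorial, giving the meso cis ketone.

Step 2
Reactants: 2 cis-2,6-dimethylcyclohexanone; 3 acrolein
Product: 6 (4R,10S)-TMS-protected aldol ketone (C9 epimers), via lithium (R)-enolate 4 (not isolated), via lithium aldolate 5 (not isolated)
Conditions: (R,R)-[PhCH(Me)]2NH·HCl, n-BuLi (2 equiv), THF, −78 °C; 2; then 3, −78 °C, 10 min; then TMSCl, −78 → −30 °C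
Reagents that add atoms: chlorotrimethylsilane C[Si](C)(C)Cl
Why: Enantioselective deprotonation of a meso ketone with a C2-symmetric lithium amide/LiCl (Simpkins–Koga desymmetrisation) removes one of the two enantiotopic axial α-hydrogens so that C4 stays R, the tetrasubstituted enolate then adds 1,2 to acrolein (aldol addition) by axial attack anti to the C4 methyl to set quaternary C10, and silylation freezes the retro-aldol-prone aldolate, while both C9 epimers are carried on because C9 is reset in steps 6 and 7.

Step 3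
Reactants: 7 3-chloro-2-(chloromethyl)prop-1-ene
Product: 8 methyl 3-(chloromethyl)but-3-enoate
Conditions: 7 (3 equiv), CO (1 atm), MeOH, PdCl2(PPh3)2 (2 mol %), K2CO3, THF, 25 °C
Reagents that add atoms: carbon monoxide [C-]#[O+]; methanol CO
Why: Pd-catalysed alkoxycarbonylation of an allylic chloride (π-allyl formation, CO insertion, methanolysis) is held at the mono-ester by the excess of symmetric dichloride, and no stereocentre is formed.

Step 4
Reactants: 6 TMS-protected aldol ketone; 8 methyl 3-(chloromethyl)but-3-enoate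
Product: 11 (4R,5S,10S)-diene diol ester (C9 epimers), via allylzinc chloride 9 (not isolated), via TMS ether adduct 10 (not isolated)
Conditions: Zn dust, LiCl, THF, 0 °C → rt (Barbier mode); then 1 M HCl, THF, 0 °C
Reagents that add atoms: none
Why: Barbier-type allylzinc addition through a cyclic SE2' transition state tolerates both the ester and the 2,2,6-trisubstituted ketone, the axial non-chelating C9 side chain blocks one face so that C6 enters axially from the other (C5 S, C6 trans to C9), and the acidic work-up removes the TMS group.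

Step 5
Reactants: 11 diene diol ester
Product: 12 trans-decalin allylic alcohol (C9 epimers)
Conditions: Grubbs II (5 mol %), CH2Cl2 (5 mM), 40 °C
Reagents that add atoms: none
Why: Ring-closing metathesis of the vinyl carbinol with the 1,1-disubstituted alkene closes the six-membered ring B through the ring-flipped conformer with C6 and C9 diequatorial, is driven by loss of ethene, and touches no stereocentre.

Step 6
Reactants: 12 trans-decalin allylic alcohol
Product: 13 trans-decalin enone ester
Conditions: Dess–Martin periodinane, pyridine, CH2Cl2, 0 °C → rt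
Reagents that add atoms: none
Why: Dess–Martin oxidation under near-neutral conditions converts both C9 epimers into one enone without triggering retro-aldol cleavage or vinylogous loss of the tertiary C5–OH.

Step 7
Reactants: 13 trans-decalin enone ester
Product: 15 5α,9β-dihydroxy trans-γ-lactone, via triol ester 14 (not isolated)
Conditions: BH3·SMe2 (3 equiv), THF, 0 °C → rt; then 30% H2O2, NaOH, 0 °C; then 1 M HCl to pH 3
Reagents that add atoms: hydrogen peroxide OO
Why: In this borane reduction/hydroboration–oxidation of a cyclic enone to a trans-1,2-diol, hydride reaches C9 from the face opposite the axial angular methyl (equatorial 9β-OH), the C5–O-bound borane adds syn across C7=C8 from that same α-face with boron on the less substituted C8, and oxidation with retention followed by lactonisation gives the all-equatorial array with a trans-fused lactone.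

Step 8
Reactants: 15 5α,9β-dihydroxy trans-γ-lactone
Product: 18 α-methylene lactone diol, via Mannich base 16 (not isolated), via methiodide 17 (not isolated)
Conditions: LDA (3.5 equiv), THF, −78 °C; CH2=NMe2+ I−, −78 → 0 °C; then MeI, THF, rt; then sat. aq NaHCO3, CH2Cl2
Reagents that add atoms: N,N-dimethylmethyleneiminium iodide (Eschenmoser's salt) C=[N+](C)C.[I-]
Why: Aminomethylation of the lactone enolate with Eschenmoser's salt, N-methylation and Hofmann-type β-elimination install C13, the two hydroxyl groups ride through as alkoxides, and doing this before acylation avoids a strong base on the side-chain stereocentre.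

Step 9
Reactants: 18 α-methylene lactone diol; 19 (R)-2-methylbutanoic acid
Product: 20 9-O-[(R)-2-methylbutanoyl] ester
Conditions: DCC, DMAP, CH2Cl2, 0 °C → rt
Reagents that add atoms: none
Why: Steglich esterification acylates only the secondary equatorial C9–OH because the tertiary C5–OH is inert, and the mild carbodiimide activation preserves the configuration of 19.

Step 10
Reactants: 20 9-O-[(R)-2-methylbutanoyl] ester
Product: 21 C5 tertiary hydroperoxide
Conditions: 50% aq H2O2 (30 equiv), cat. H2SO4, DME, 0 °C
Reagents that add atoms: hydrogen peroxide OO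
Why: In this acid-catalysed perhydrolysis (SN1) of a tertiary alcohol, the C5 cation is captured by the large excess of H2O2 from the face opposite the two flanking axial methyl groups, the lactone, ester and acrylate tolerate cold acid, and the C5 configuration is later erased.

Step 11
Reactants: 21 C5 tertiary hydroperoxide
Product: 24 Ineupatorolide A, via peroxytrifluoroacetate 22 (not isolated), via bridged ketal trifluoroacetate 23 (not isolated)
Conditions: (CF3CO)2O, 2,6-lutidine, CH2Cl2, −40 → 0 °C; then pH 7 phosphate buffer, THF, 0 °C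
Reagents that add atoms: none
Why: In this Criegee rearrangement, O-acylation makes the O–O bond ionise while the best migrating group, the tertiary alkyl C10, shifts from C5 to oxygen with retention (C10 S), ion-pair return gives the 11-oxabicyclo[4.4.1]undecane ketal ester, and its hydrolysis opens the hemiketal to the C5 ketone and the C10 tertiary alcohol of the ten-membered ring.

## Compound list

1 | 2,6-dimethylphenol | Cc1cccc(C)c1O | starting material
2 | cis-(2R,6S)-2,6-dimethylcyclohexan-1-one (meso) | C[C@H]1CCC[C@@H](C)C1=O | intermediate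
3 | acrolein (prop-2-enal) | C=CC=O | starting material
4 | lithium (6R)-2,6-dimethylcyclohex-1-en-1-olate (C4 R) | CC1=C(O[Li])[C@H](C)CCC1 | intermediate
5 | lithium 1-[(1S,3R)-1,3-dimethyl-2-oxocyclohexyl]prop-2-en-1-olate (C9 epimers; methyl groups cis) | C=CC(O[Li])[C@]1(C)CCC[C@@H](C)C1=O | intermediate
6 | (2S,6R)-2,6-dimethyl-2-[1-(trimethylsilyloxy)prop-2-en-1-yl]cyclohexan-1-one (C9 epimers; methyl groups cis) | C=CC(O[Si](C)(C)C)[C@]1(C)CCC[C@@H](C)C1=O | intermediate
7 | 3-chloro-2-(chloromethyl)prop-1-ene | ClCC(=C)CCl | starting material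
8 | methyl 3-(chloromethyl)but-3-enoate | COC(=O)CC(=C)CCl | intermediate
9 | [2-(2-methoxy-2-oxoethyl)prop-2-en-1-yl]zinc chloride | COC(=O)CC(=C)C[Zn]Cl | intermediate
10 | C9-O-TMS ether of 11 | C=CC(O[Si](C)(C)C)[C@]1(C)CCC[C@@H](C)[C@@]1(O)CC(=C)CC(=O)OC | intermediate
11 | methyl 3-{[(1S,2S,6R)-1-hydroxy-2-(1-hydroxyprop-2-en-1-yl)-2,6-dimethylcyclohexyl]methyl}but-3-enoate (C9 epimers; C6 trans to C9) | C=CC(O)[C@]1(C)CCC[C@@H](C)[C@@]1(O)CC(=C)CC(=O)OC | intermediate
12 | methyl 2-[(4aS,5R,8aS)-1,4a-dihydroxy-5,8a-dimethyl-1,4,4a,5,6,7,8,8a-octahydronaphthalen-3-yl]acetate (trans-decalin, C9 epimers) | COC(=O)CC1=CC(O)[C@]2(C)CCC[C@@H](C)[C@@]2(O)C1 | intermediate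
13 | methyl 2-[(4aS,5R,8aR)-4a-hydroxy-5,8a-dimethyl-1-oxo-1,4,4a,5,6,7,8,8a-octahydronaphthalen-3-yl]acetate (5α-OH, 10β-Me, 4β-Me) | COC(=O)CC1=CC(=O)[C@]2(C)CCC[C@@H](C)[C@@]2(O)C1 | intermediate
14 | methyl (4R,5S,7S,8S,9S,10S)-5α,8α,9β-trihydroxy-13-nor-eudesman-12-oate | COC(=O)C[C@H]1[C@H](O)[C@@H](O)[C@]2(C)CCC[C@@H](C)[C@@]2(O)C1 | intermediate
15 | (4R,5S,7S,8S,9S,10S)-5α,9β-dihydroxy-13-nor-eudesman-12,8α-olide (7αH, 8βH, trans-lactone) | C1C(=O)O[C@@H]2[C@@H](O)[C@]3(C)CCC[C@@H](C)[C@@]3(O)C[C@@H]12 | intermediate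
16 | 11-(dimethylaminomethyl) derivative of 15 (C11 epimers) | CN(C)CC1C(=O)O[C@@H]2[C@@H](O)[C@]3(C)CCC[C@@H](C)[C@@]3(O)C[C@@H]12 | intermediate
17 | methiodide of 16 | C[N+](C)(C)CC1C(=O)O[C@@H]2[C@@H](O)[C@]3(C)CCC[C@@H](C)[C@@]3(O)C[C@@H]12.[I-] | intermediate
18 | (4R,5S,7S,8S,9S,10S)-5α,9β-dihydroxyeudesm-11(13)-en-12,8α-olide | C=C1C(=O)O[C@@H]2[C@@H](O)[C@]3(C)CCC[C@@H](C)[C@@]3(O)C[C@@H]12 | intermediate
19 | (R)-2-methylbutanoic acid | CC[C@@H](C)C(=O)O | starting material
20 | 5α-hydroxy-9β-[(R)-2-methylbutanoyloxy]eudesm-11(13)-en-12,8α-olide | C=C1C(=O)O[C@@H]2[C@@H](OC(=O)[C@H](C)CC)[C@]3(C)CCC[C@@H](C)[C@@]3(O)C[C@@H]12 | intermediate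
21 | 5α-hydroperoxy-9β-[(R)-2-methylbutanoyloxy]eudesm-11(13)-en-12,8α-olide | C=C1C(=O)O[C@@H]2[C@@H](OC(=O)[C@H](C)CC)[C@]3(C)CCC[C@@H](C)[C@@]3(OO)C[C@@H]12 | intermediate
22 | 5α-peroxytrifluoroacetate of 21 | C=C1C(=O)O[C@@H]2[C@@H](OC(=O)[C@H](C)CC)[C@]3(C)CCC[C@@H](C)[C@@]3(OOC(=O)C(F)(F)F)C[C@@H]12 | intermediate
23 | 5,10-epoxy-5-trifluoroacetoxy germacranolide (11-oxabicyclo[4.4.1]undecane ketal ester) | C=C1C(=O)O[C@@H]2[C@@H](OC(=O)[C@H](C)CC)[C@]3(C)CCC[C@@H](C)[C@](O3)(OC(=O)C(F)(F)F)C[C@@H]12 | intermediate
24 | Ineupatorolide A (4R,7S,8S,9R,10S,2'R) | C=C1C(=O)O[C@@H]2[C@@H](OC(=O)[C@H](C)CC)[C@@](C)(O)CCC[C@@H](C)C(=O)C[C@@H]12 | target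

## Step count

- Total step count: 11.
- Longest linear sequence: 10 (steps 1, 2, 4–11).

## Steps most likely to fail

**Step 2.** The risks are modest ee in removing a tertiary α-hydrogen, retro-aldol cleavage of the quaternary aldolate, and competing 1,4-addition.

The fallback sets out from 2 and comes back at 6. It gives up the chiral base and resolves at the carbinol instead. LDA, then 3, then a cold aqueous quench give the racemic aldols F1 (cis-dimethyl series, both C9 epimers). Sharpless kinetic resolution follows, with Ti(OiPr)4, D-(−)-DIPT, t-BuOOH and 4 Å sieves at −20 °C to about 55% conversion. It converts the (9S)-carbinols into the epoxy alcohols F2 and leaves the (9R)-carbinols. Among these, the (4R,9R,10S)-aldol F3 is separated by chromatography from its diastereomer, the (4S,9R,10R)-aldol F4. TMSCl/imidazole turns F3 into 6 as a single C9 epimer.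

**Step 10.** The risks are E1 loss to the Δ4 or Δ5(6) olefin, which would scramble C4, and slow ionisation next to the oxygenated ring.

The fallback sets out from 20 and comes back at 21. It replaces the cation by a radical. Methyl chlorooxoacetate, Et3N and DMAP give the mixed methyl oxalate F5. One equivalent of CsOH in aqueous THF at 0 °C gives the caesium oxalate F6. Visible-light photoredox oxidation (Ir[dF(CF3)ppy]2(dtbbpy)PF6, blue LED) under O2 expels two CO2 and forms the tertiary C5 radical. O2 captures this radical faster than any Giese addition, so 21 forms without C4 ever becoming sp2.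

**Step 11.** The risk is that the β-acyloxy group on C9 lowers the migratory aptitude of C10, so that C4 migrates instead and ring A is enlarged.

The fallback sets out from 18 and comes back at 24. The ring expansion is run before the acylation, on the less electron-poor substrate. Perhydrolysis of 18 as in step 10 gives the dihydroxy-series hydroperoxide F7. 4-Nitrobenzoyl chloride/pyridine at −20 °C acylates only the OOH group, giving the perester F8. On warming in CH2Cl2 this rearranges to the bridged ketal 4-nitrobenzoate F9. Buffered aqueous THF releases the 9,10-diol ketone F10. Steglich esterification with 19 then takes place only at the secondary C9–OH and gives 24.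

## Further compounds

F1 | step 2 | racemic 2-(1-hydroxyprop-2-en-1-yl)-2,6-dimethylcyclohexan-1-one (cis-dimethyl series, both C9 epimers) | C=CC(O)C1(C)CCCC(C)C1=O
F2 | step 2 | 2-[hydroxy(oxiran-2-yl)methyl]-2,6-dimethylcyclohexan-1-one (from the (9S)-carbinols, isomer mixture) | OC(C1CO1)C1(C)CCCC(C)C1=O
F3 | step 2 | (4R,9R,10S)-aldol | C=C[C@@H](O)[C@]1(C)CCC[C@@H](C)C1=O
F4 | step 2 | (4S,9R,10R)-aldol | C=C[C@@H](O)[C@@]1(C)CCC[C@H](C)C1=O
F5 | step 10 | C5 methyl oxalate of 20 | C=C1C(=O)O[C@@H]2[C@@H](OC(=O)[C@H](C)CC)[C@]3(C)CCC[C@@H](C)[C@@]3(OC(=O)C(=O)OC)C[C@@H]12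
F6 | step 10 | C5 caesium oxalate of 20 | C=C1C(=O)O[C@@H]2[C@@H](OC(=O)[C@H](C)CC)[C@]3(C)CCC[C@@H](C)[C@@]3(OC(=O)C(=O)[O-])C[C@@H]12.[Cs+]
F7 | step 11 | 5α-hydroperoxy-9β-hydroxyeudesm-11(13)-en-12,8α-olide | C=C1C(=O)O[C@@H]2[C@@H](O)[C@]3(C)CCC[C@@H](C)[C@@]3(OO)C[C@@H]12
F8 | step 11 | 5α-peroxy-4-nitrobenzoate of F7 | C=C1C(=O)O[C@@H]2[C@@H](O)[C@]3(C)CCC[C@@H](C)[C@@]3(OOC(=O)c4ccc(cc4)[N+](=O)[O-])C[C@@H]12
F9 | step 11 | 5,10-epoxy-5-(4-nitrobenzoyloxy)-9-hydroxy germacranolide (bridged ketal ester) | C=C1C(=O)O[C@@H]2[C@@H](O)[C@]3(C)CCC[C@@H](C)[C@](O3)(OC(=O)c4ccc(cc4)[N+](=O)[O-])C[C@@H]12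
F10 | step 11 | 9-O-deacyl-ineupatorolide A (9,10-diol ketone) | C=C1C(=O)O[C@@H]2[C@@H](O)[C@@](C)(O)CCC[C@@H](C)C(=O)C[C@@H]12
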